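(Readings and results were computed with made-up constants.)

The reckoning freezes the coupling partner at its charge: at the conversion asked about, the flask has used 13.3% of it.

- noon: left-handed substrate 0.12 M; right-handed substrate 0.12 M; coupling partner 6 equiv; free catalyst 0.05 mol%; run made earlier
- flask: left-handed substrate 0.12 M; coupling partner 3.00 equiv; free catalyst 0.05 mol%; right-handed substrate 0.12 M
noon run (percent of the left-handed substrate and right-handed substrate together charged)

| time / h | left-handed product / % |
|---|---|
| 0.200 | 7.7 |
| 0.333 | 10.7 |
| 0.500 | 15.6 |
| 0.833 | 22.9 |
| 1.33 | 30.8 |
| 2.50 | 38.3 |

(scatter of a reading: 0.5 percentage points)
- free catalyst is single-handed; left-handed substrate and right-handed substrate are mirror images of each other, charged as a racemate, each of them at the stated concentration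
- on the list of suspects stand: free catalyst + right-handed substrate <-> catalyst intermediate B; coupling partner + catalyst intermediate A -> free catalyst + left-handed product; free catalyst + left-handed substrate <-> catalyst intermediate A; coupling partner + catalyst intermediate B -> free catalyst + right-handed product; coupling partner + free catalyst -> spent catalyst A; free catalyst -> spent catalyst B
- no earlier run changes the charge of coupling partner; that part of a forecast is a guess
- apparent order in coupling partner when 20% of the left-handed substrate and right-handed substrate together are converted (percent change of the rate of making left-handed product for one percent more coupling partner charged)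
- factor on the rate of making left-handed product when 20% of the left-handed substrate and right-handed substrate together are converted if coupling partner is charged twice over

In the noon run, the readings give the logarithm of the left-handed substrate's fall a slope of 0.735 h⁻¹ up to 0.833 h, but of 0.423 h⁻¹ between 1.33 h and 2.50 h. Taken as catalyst decay, this drop gives a decay constant of about 0.368 h⁻¹, as a reading with the scatter of those points.

My own guess is a rate proportional to the coupling partner, and, with no right-handed product read, all of the conversion is counted as left-handed product. The flask with undiminished catalyst is then reckoned to need 1.39 h. Decay constant times that time is the lost share 0.512: the part of the catalyst gone on arrival. In this reckoning, less coupling partner lowers the rate directly and also through the catalyst lost on the longer way to that conversion, so the order is one over one minus the lost share, 2.05, and the doubling factor is 3.05.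

The forecast, which rests on “a mid-range guess”, gives an order of 0.4 and a factor of 1.3, both lower than this reckoning.

The flask gives order 1.7 and factor 2.66.

    free catalyst + right-handed substrate ⇌ catalyst intermediate B (K = 13.0 M⁻¹, k = 1.70 × 10⁵ M⁻¹ h⁻¹)
    coupling partner + catalyst intermediate A → free catalyst + left-handed product (k = 4200 M⁻¹ h⁻¹)
    free catalyst + left-handed substrate ⇌ catalyst intermediate A (K = 26.0 M⁻¹, k = 4.30 × 10⁵ M⁻¹ h⁻¹)
    coupling partner + catalyst intermediate B → free catalyst + right-handed product (k = 1400 M⁻¹ h⁻¹)
    coupling partner + free catalyst → spent catalyst A (k = 0.0760 M⁻¹ h⁻¹)
    free catalyst → spent catalyst B (k = 1.80 h⁻¹)

At 1.20 h the flask holds 36.3% of its catalyst as spent catalyst B, less than the lost share, and 0.512% as spent catalyst A. At 1.11 h free catalyst has a half-life of 0.385 h towards spent catalyst B, shorter than its 29 h towards spent catalyst A. For the run with twice the coupling partner, the lost share puts the time to that conversion at 0.412 of the flask's, and that run gives 0.441.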